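**Fixed count.** Every exchange leaves the count of starting complex in a flask unchanged, so after the feed it stands at 0.0400 M, and I used that count to choose which charge of incoming ligand to run next, aiming at the highest free complex with one exchanged at the end.

| setting | theta | epsilon | beta |
|---|---|---|---|
| starting complex | 0.050 M | 0.050 M | 0.050 M |
| incoming ligand | 0.120 M | 0.250 M | 0.500 M |
| leaving ligand | 0.250 M (fed, over 40 min) | 0.250 M (fed, over 40 min) | 0.250 M (fed, over 40 min) |
| time | 10 h | 10 h | 10 h |
| remark | the fed solution adds 0.25 times the starting volume | the fed solution adds 0.25 times the starting volume | the fed solution adds 0.25 times the starting volume |

    starting complex + incoming ligand ⇌ leaving ligand + complex with one exchanged (K1 = 0.66, k1 = 0.064 /M/min)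
    complex with one exchanged + incoming ligand ⇌ leaving ligand + complex with two exchanged (K2 = 39, k2 = 0.015 /M/min)
    complex with two exchanged + incoming ligand ⇌ leaving ligand + complex with three exchanged (K3 = 3.3, k3 = 0.26 /M/min)
    complex with three exchanged + incoming ligand ⇌ leaving ligand + complex with four exchanged (K4 = 0.33, k4 = 0.065 /M/min)
    starting complex + complex with one exchanged ⇌ idle adduct, settled at all times (K5 = 63 /M)

- a species is counted by the starting complex in it: one idle adduct counts as two
- amounts and yields of complex with one exchanged count idle adduct too
- charges are per starting volume, the dose included; the dosed solution carries all of it
- in an amount of complex with one exchanged, one idle adduct counts as one complex with one exchanged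
- the concentration of complex with one exchanged that is asked is that of its free form alone
- "hardly changes" means that all values lie within two and a half points (for a concentration: within two and a half percent of the largest)
- run time (theta): 10 h

1. [complex with one exchanged] (only what is free in solution) at the end for theta, epsilon, beta, in this order
2. how the row runs (rises, then falls / rises all the way / falls, then rises / falls all the way / hardly changes)

**Balanced pool.** I called the pool the free starting complex, the free complex with one exchanged and the idle adduct. I took the first exchange as balanced, because in theta its forward half-life of 1.5 h is shorter than the run, and I extended that to the other flasks. The free ratio c(complex with one exchanged)/c(starting complex) is then 0.66 times the charged ratio of incoming to leaving ligand, the dilution cancelling: 0.317, 0.660 and 1.32 for theta, epsilon and beta. Counting the adduct twice, with the whole count in the pool, left free c(complex with one exchanged) of 0.00608 M, 0.00932 M and 0.0132 M.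

**Pool time.** The second exchange takes the free form, not the adduct, and it is the rate-limiting step of the way onward, its half-life in theta being 6.4 h against 0.37 h for the next exchange. So I defined the pool time as the pool divided by the rate of the second exchange, which for beta at the opening was 8.39 h, against 23.9 h for epsilon and 76.1 h for theta. The run outlasts it in beta but not in theta. Solving the balance for a small change of the pool, I found free complex going as the pool to the power 0.731, 0.707 and 0.705 for theta, epsilon and beta, so about 0.7, and I let each pool drain at a rate following that power from its opening pool time, which gave 0.00554 M, 0.00681 M and 0.00472 M. Epsilon stood highest, so I chose it, though I expected these figures to be high, since the charged ratio counts no incoming ligand spent and no leaving ligand made.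

**The forecast.** It gave 0.0046 M, 0.0055 M and 0.0048 M, so rises, then falls, saying that “in beta the much faster drain has depleted the pool by 10 h”. Its middle value lay below mine, while its shape was the same.

**The result.** The flasks ended at 0.00461 M, 0.00584 M and 0.00499 M, so the row rises, then falls, with epsilon highest. The row turns at 0.29 M of incoming ligand, where it reaches 0.00590 M. I then put the end readings at 10.0 h into the pool time, using the pool left after the complexes with two, three and four exchanged and the incoming ligand and free complex then present: beta had 11.5 h left, and theta had 115 h.

The rate constants were drawn at random within sensible limits; no experiment stands behind them.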